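**Plan**

1. Retrosynthetic cuts, in order: (a) the prenyl–C6 bond of the six-membered ring (dearomative C-prenylation of a hexasubstituted arene); (b) the bond from the exocyclic CH2 to C4 of the six-membered ring (arene C–H plus cyclopentane carbaldehyde); (c) the cyclopentane bond C1–C2; (d) the aryl–acyl bond.
2. Enabling feature: in the cyclopentane, carbinol carbon C2 (Me, OH) is beta to the exocyclic CH2 on C1. Raising that CH2 to CHO gives a beta-hydroxy aldehyde, so bond C1–C2 is an aldol retron, and the ring opens to a 1,6-keto aldehyde, the cleaved cyclohexene of limonene.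
3. Forward: the six-membered ring is bought as 2,4,6-trihydroxytoluene and acylated. The cyclopentane, the only ring that is made, is closed by aldol addition. Aldehyde and arene are joined by reductive alkylation, the arene is dearomatized by prenylation, and the silyl group is removed.
4. Stereochemistry: cyclopentane C5 comes from (R)-limonene (as its oxide). C1 and C2 are set in the aldol (substrate bias, L-proline, reversibility). The acyl alpha carbon comes from (S)-2-methylbutanoic acid. Quaternary C6 is set by a chiral palladium catalyst.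

Key step: step 2

Remark: the target is treated as the drawn enol tautomer of a beta-triketone, and the (6R) descriptor refers to that tautomer; commercial (4R)-limonene oxide is a cis/trans mixture, and both isomers give the same keto aldehyde.

**Route**

Step 1
Reactants: 1 (4R)-limonene 1,2-oxide (commercial cis/trans mixture)
Product: 2 (3R)-6-oxo-3-(prop-1-en-2-yl)heptanal
Conditions: H5IO6 (1.2 equiv), THF/H2O, 0 °C to rt
Reagents that add atoms: water, O
Why: Acid-promoted hydrolysis of the epoxide to the 1,2-diol and periodate glycol cleavage in one flask (periodic acid cleavage of an epoxide) should open the ring of both epoxide isomers to the same keto aldehyde, leaving the isopropenyl alkene and the limonene stereocenter (now C3) untouched.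

Step 2
Reactants: 2 (3R)-6-oxo-3-(prop-1-en-2-yl)heptanal
Product: 4 (1S,2R,5R)-2-hydroxy-2-methyl-5-(prop-1-en-2-yl)cyclopentane-1-carbaldehyde, via proline enamine 3 (not isolated)
Conditions: L-proline (20 mol%), DMSO, 23 °C
Reagents that add atoms: none
Why: L-Proline should condense with the aldehyde of 2 (far faster than with the methyl ketone) to give E-enamine 3, whose nucleophilic carbon adds to the ketone activated by the carboxylic acid, and hydrolysis of the iminium releases 4 and the catalyst; the closest known reaction type is the amine- or proline-catalysed intramolecular enolexo aldolization of keto aldehydes. The cyclopentane closes in a 5-exo-trig (5-enolexo) mode, joining the aldehyde alpha carbon (C1) to the ketone carbon (C2). Carbinol centre C2 is controlled by the acid-bound transition state, which holds enamine and carbonyl oxygen syn and so places OH cis to CHO, and by the existing isopropenyl centre C5, which sits pseudo-equatorial so that methyl ends cis-1,3 to it. C1 is controlled by C5 through the E-enamine (CHO trans to isopropenyl; L-proline is expected to be the matched catalyst, giving the same sense at the alpha carbon as in intermolecular aldehyde-donor aldols) and, being enolizable, can settle trans to both methyl and isopropenyl. Because the aldol is reversible, the mixture should drift to this most stable isomer, with the three carbon substituents trans-1,2, trans-1,2 and cis-1,3 and OH hydrogen-bonded to CHO. The step needs addition without dehydration to the conjugated enal and without ketone-enamine chemistry; room temperature, the absence of strong acid or base and the aldehyde preference of the secondary amine should secure this.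

Step 3
Reactants: 4 (1S,2R,5R)-2-hydroxy-2-methyl-5-(prop-1-en-2-yl)cyclopentane-1-carbaldehyde
Product: 5 (1S,2R,5R)-2-methyl-5-(prop-1-en-2-yl)-2-[(triethylsilyl)oxy]cyclopentane-1-carbaldehyde
Conditions: TESOTf, 2,6-lutidine, CH2Cl2, −78 °C
Reagents that add atoms: triethylsilyl trifluoromethanesulfonate, CC[Si](CC)(CC)OS(=O)(=O)C(F)(F)F
Why: Silyl triflate with a hindered pyridine base silylates tertiary alcohols at low temperature (silyl ether protection), which should block retro-aldol cleavage in the later amine-catalysed step without enolizing the aldehyde.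

Step 4
Reactants: 6 (2S)-2-methylbutanoic acid
Product: 7 (2S)-2-methylbutanoyl chloride
Conditions: (COCl)2, DMF (cat.), CH2Cl2, 0 °C to rt; concentrate, use crude
Reagents that add atoms: oxalyl chloride, O=C(Cl)C(Cl)=O
Why: Acid chloride formation through the chloroiminium (Vilsmeier-type) activator runs without base at low temperature, so the alpha stereocenter should not enolize.

Step 5
Reactants: 8 2,4,6-trihydroxytoluene; 7 (2S)-2-methylbutanoyl chloride
Product: 9 (2S)-2-methyl-1-(2,4,6-trihydroxy-3-methylphenyl)butan-1-one
Conditions: AlCl3 (3.5 equiv), PhNO2, 0 °C to rt; aq. HCl work-up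
Reagents that add atoms: none
Why: Friedel–Crafts C-acylation of the electron-rich phloroglucinol should give one regioisomer because the two open ring positions of 8 are equivalent, the new ketone deactivates the ring toward a second acylation, and the low temperature protects the alpha stereocenter.

Step 6
Reactants: 5 (1S,2R,5R)-2-methyl-5-(prop-1-en-2-yl)-2-[(triethylsilyl)oxy]cyclopentane-1-carbaldehyde; 9 (2S)-2-methyl-1-(2,4,6-trihydroxy-3-methylphenyl)butan-1-one
Product: 11 (2S)-2-methyl-1-[2,4,6-trihydroxy-3-methyl-5-({(1S,2R,5R)-2-methyl-5-(prop-1-en-2-yl)-2-[(triethylsilyl)oxy]cyclopentyl}methyl)phenyl]butan-1-one, via ortho-quinone methide 10 (not isolated)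
Conditions: L-proline (20 mol%), Hantzsch ester (diethyl 2,6-dimethyl-1,4-dihydropyridine-3,5-dicarboxylate, 1.2 equiv), EtOH, rt to 40 °C
Reagents that add atoms: none
Why: Amine-mediated Knoevenagel-type condensation of the aldehyde with the only free ring carbon of 9 should give ortho-quinone methide 10, which the dihydropyridine reduces by conjugate hydride transfer with rearomatization (three-component reductive alkylation); no stereocenter is created, and the enolizable C1 of the cyclopentane already holds its thermodynamic configuration.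

Step 7
Reactants: 11 (2S)-2-methyl-1-[2,4,6-trihydroxy-3-methyl-5-({(1S,2R,5R)-2-methyl-5-(prop-1-en-2-yl)-2-[(triethylsilyl)oxy]cyclopentyl}methyl)phenyl]butan-1-one
Product: 12 (6R)-3,5-dihydroxy-6-methyl-6-(3-methylbut-2-en-1-yl)-2-[(2S)-2-methylbutanoyl]-4-({(1S,2R,5R)-2-methyl-5-(prop-1-en-2-yl)-2-[(triethylsilyl)oxy]cyclopentyl}methyl)cyclohexa-2,4-dien-1-one
Conditions: Pd2(dba)3·CHCl3 (2.5 mol%), trans-N,N'-(cyclohexane-1,2-diyl)bis[2-(diphenylphosphino)benzamide] (7.5 mol%, as whichever enantiomer delivers the 6R configuration), prenyl acetate (1.1 equiv), Et3N (1.2 equiv), CH2Cl2, 0 °C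
Reagents that add atoms: prenyl acetate (3-methylbut-2-en-1-yl acetate), CC(C)=CCOC(C)=O
Why: Proposed new method: zerovalent palladium should ionize prenyl acetate to a 1,1-dimethylallyl palladium cation held in the chiral pocket of the bisphosphine ligand, and the ammonium phenolate of 11 should attack it outer-sphere at the unsubstituted allyl terminus through the methyl-bearing ring carbon (ortho to the most acidic, non-chelated OH and far less hindered than the carbon carrying the branched cyclopentylmethyl group), the ligand selecting the face of the flat nucleophile and hence the configuration of the new quaternary carbon, while kinetically formed O-prenyl ethers re-ionize under the catalyst and funnel to the enol-stabilized C-alkylated product; the closest known reaction types are palladium-catalysed enantioselective allylic dearomatization of naphthols and linear-selective asymmetric prenylation of prochiral oxindole nucleophiles with this ligand family, together with non-asymmetric palladium-catalysed dearomative allylation of acylphloroglucinols; the sense of induction cannot be predicted with confidence, and both enantiomers of the ligand are to be tried.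

Step 8
Reactants: 12 (6R)-3,5-dihydroxy-6-methyl-6-(3-methylbut-2-en-1-yl)-2-[(2S)-2-methylbutanoyl]-4-({(1S,2R,5R)-2-methyl-5-(prop-1-en-2-yl)-2-[(triethylsilyl)oxy]cyclopentyl}methyl)cyclohexa-2,4-dien-1-one
Product: 13 (6R)-3,5-dihydroxy-4-{[(1S,2R,5R)-2-hydroxy-2-methyl-5-(prop-1-en-2-yl)cyclopentyl]methyl}-6-methyl-6-(3-methylbut-2-en-1-yl)-2-[(2S)-2-methylbutanoyl]cyclohexa-2,4-dien-1-one (target)
Conditions: HF·pyridine, pyridine, THF, 0 °C
Reagents that add atoms: none
Why: Fluoride cleaves the Si–O bond (desilylation), and the pyridine buffer should prevent ionization of the tertiary alcohol or its acid-catalysed cyclization onto the neighbouring enol.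

**Compound list**

1 | (4R)-limonene 1,2-oxide, cis/trans mixture | CC12OC1C[C@@H](CC2)C(C)=C | starting material
2 | (3R)-6-oxo-3-(prop-1-en-2-yl)heptanal | C=C(C)[C@@H](CC=O)CCC(C)=O | intermediate
3 | L-proline E-enamine of 2 | C=C(C)[C@@H](/C=C/N1CCC[C@H]1C(=O)O)CCC(C)=O | intermediate
4 | (1S,2R,5R)-2-hydroxy-2-methyl-5-(prop-1-en-2-yl)cyclopentane-1-carbaldehyde | C=C(C)[C@@H]1CC[C@@](C)(O)[C@H]1C=O | intermediate
5 | (1S,2R,5R)-2-methyl-5-(prop-1-en-2-yl)-2-[(triethylsilyl)oxy]cyclopentane-1-carbaldehyde | C=C(C)[C@@H]1CC[C@@](C)(O[Si](CC)(CC)CC)[C@H]1C=O | intermediate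
6 | (2S)-2-methylbutanoic acid | CC[C@H](C)C(=O)O | starting material
7 | (2S)-2-methylbutanoyl chloride | CC[C@H](C)C(=O)Cl | intermediate
8 | 2,4,6-trihydroxytoluene | Cc1c(O)cc(O)cc1O | starting material
9 | (2S)-2-methyl-1-(2,4,6-trihydroxy-3-methylphenyl)butan-1-one | CC[C@H](C)C(=O)c1c(O)cc(O)c(C)c1O | intermediate
10 | ortho-quinone methide from 5 and 9 | C=C(C)[C@@H]1CC[C@@](C)(O[Si](CC)(CC)CC)[C@H]1C=C1C(=O)C(C)=C(O)C(C(=O)[C@@H](C)CC)=C1O | intermediate
11 | (2S)-2-methyl-1-[2,4,6-trihydroxy-3-methyl-5-({(1S,2R,5R)-2-methyl-5-(prop-1-en-2-yl)-2-[(triethylsilyl)oxy]cyclopentyl}methyl)phenyl]butan-1-one | C=C(C)[C@@H]1CC[C@@](C)(O[Si](CC)(CC)CC)[C@H]1Cc1c(O)c(C)c(O)c(C(=O)[C@@H](C)CC)c1O | intermediate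
12 | (6R)-3,5-dihydroxy-6-methyl-6-(3-methylbut-2-en-1-yl)-2-[(2S)-2-methylbutanoyl]-4-({(1S,2R,5R)-2-methyl-5-(prop-1-en-2-yl)-2-[(triethylsilyl)oxy]cyclopentyl}methyl)cyclohexa-2,4-dien-1-one | C=C(C)[C@@H]1CC[C@@](C)(O[Si](CC)(CC)CC)[C@H]1CC1=C(O)[C@@](C)(CC=C(C)C)C(=O)C(C(=O)[C@@H](C)CC)=C1O | intermediate
13 | (6R)-3,5-dihydroxy-4-{[(1S,2R,5R)-2-hydroxy-2-methyl-5-(prop-1-en-2-yl)cyclopentyl]methyl}-6-methyl-6-(3-methylbut-2-en-1-yl)-2-[(2S)-2-methylbutanoyl]cyclohexa-2,4-dien-1-one | C=C(C)[C@@H]1CC[C@@](C)(O)[C@H]1CC1=C(O)[C@@](C)(CC=C(C)C)C(=O)C(C(=O)[C@@H](C)CC)=C1O | target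

**Count and risks**

Total step count: 8. Longest linear sequence: 6 steps (steps 1, 2, 3, 6, 7, 8).

Steps most likely to fail:

Step 7. The risks are poor facial selectivity at the new quaternary carbon, competing alkylation at the ring carbon that carries the cyclopentylmethyl group, and attack at the substituted allyl terminus. Fallback: from 11, the classical dearomatizing C-alkylation of a fully substituted acylphloroglucinol with prenyl bromide and NaOMe in MeOH at 0 °C is used. It has no facial control and should give 12 together with the C-6 epimer of 12 F1. These are diastereomers and are separated by preparative HPLC, and the route is rejoined at 12.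

Step 2. The risks are dehydration of the aldol to the conjugated enal under amine catalysis and incomplete control of the two new centres. Fallback: from 2, the condensation is driven to completion (piperidine, AcOH, toluene, reflux) to give (5S)-2-methyl-5-(prop-1-en-2-yl)cyclopent-1-ene-1-carbaldehyde F2. Weitz–Scheffer epoxidation (H2O2, NaOH, MeOH, 0 °C) touches only the electron-poor alkene and should add anti to the isopropenyl group, giving (1S,2S,5R)-5-methyl-2-(prop-1-en-2-yl)-6-oxabicyclo[3.1.0]hexane-1-carbaldehyde F3. SmI2 in THF/MeOH at −90 °C cleaves the alpha C–O bond through the ketyl. Protonation and brief equilibration with Et3N should place CHO trans to methyl and isopropenyl, and the route is rejoined at 4.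

Step 6. The risks are loss of silanolate by beta-elimination from the enamine of 5 and slow condensation of the hindered, alpha-branched aldehyde. Fallback: the bond is made instead by sp3–sp2 Negishi coupling.
- From 5, NaBH4 in MeOH gives [(1R,2R,5R)-2-methyl-5-(prop-1-en-2-yl)-2-[(triethylsilyl)oxy]cyclopentyl]methanol F4.
- Appel iodination (I2, PPh3, imidazole) gives [(1S,2R,5R)-2-methyl-5-(prop-1-en-2-yl)-2-[(triethylsilyl)oxy]cyclopentyl]methyl iodide F5.
- Zinc dust with LiCl in THF gives the corresponding alkylzinc iodide F6.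
- From 9, N-iodosuccinimide gives (2S)-2-methyl-1-(2,4,6-trihydroxy-3-iodo-5-methylphenyl)butan-1-one F7.
- Ac2O in pyridine gives 2-iodo-4-methyl-6-[(2S)-2-methylbutanoyl]benzene-1,3,5-triyl triacetate F8.
- Coupling of F6 with F8 (Pd(OAc)2, SPhos, THF, 50 °C) should give the triacetate of 11 F9.
- K2CO3 in MeOH at 0 °C removes the acetates, and the route is rejoined at 11.

**Further compounds**

F1 | step 7 | (6S)-3,5-dihydroxy-6-methyl-6-(3-methylbut-2-en-1-yl)-2-[(2S)-2-methylbutanoyl]-4-({(1S,2R,5R)-2-methyl-5-(prop-1-en-2-yl)-2-[(triethylsilyl)oxy]cyclopentyl}methyl)cyclohexa-2,4-dien-1-one (C-6 epimer of 12) | C=C(C)[C@@H]1CC[C@@](C)(O[Si](CC)(CC)CC)[C@H]1CC1=C(O)[C@](C)(CC=C(C)C)C(=O)C(C(=O)[C@@H](C)CC)=C1O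
F2 | step 2 | (5S)-2-methyl-5-(prop-1-en-2-yl)cyclopent-1-ene-1-carbaldehyde | C=C(C)[C@@H]1CCC(C)=C1C=O
F3 | step 2 | (1S,2S,5R)-5-methyl-2-(prop-1-en-2-yl)-6-oxabicyclo[3.1.0]hexane-1-carbaldehyde, epoxide oxygen trans to isopropenyl | C=C(C)[C@@H]1CC[C@@]2(C)O[C@@]12C=O
F4 | step 6 | [(1R,2R,5R)-2-methyl-5-(prop-1-en-2-yl)-2-[(triethylsilyl)oxy]cyclopentyl]methanol | C=C(C)[C@@H]1CC[C@@](C)(O[Si](CC)(CC)CC)[C@H]1CO
F5 | step 6 | [(1S,2R,5R)-2-methyl-5-(prop-1-en-2-yl)-2-[(triethylsilyl)oxy]cyclopentyl]methyl iodide | C=C(C)[C@@H]1CC[C@@](C)(O[Si](CC)(CC)CC)[C@H]1CI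
F6 | step 6 | {[(1S,2R,5R)-2-methyl-5-(prop-1-en-2-yl)-2-[(triethylsilyl)oxy]cyclopentyl]methyl}zinc iodide | C=C(C)[C@@H]1CC[C@@](C)(O[Si](CC)(CC)CC)[C@H]1C[Zn]I
F7 | step 6 | (2S)-2-methyl-1-(2,4,6-trihydroxy-3-iodo-5-methylphenyl)butan-1-one | CC[C@H](C)C(=O)c1c(O)c(I)c(O)c(C)c1O
F8 | step 6 | 2-iodo-4-methyl-6-[(2S)-2-methylbutanoyl]benzene-1,3,5-triyl triacetate | CC[C@H](C)C(=O)c1c(OC(C)=O)c(I)c(OC(C)=O)c(C)c1OC(C)=O
F9 | step 6 | triacetate of 11 | C=C(C)[C@@H]1CC[C@@](C)(O[Si](CC)(CC)CC)[C@H]1Cc1c(OC(C)=O)c(C)c(OC(C)=O)c(C(=O)[C@@H](C)CC)c1OC(C)=O
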